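**Retrosynthetic overview**
1. Lepidine C comes from its bis(N-dimethylsulfamoyl) derivative; N–S hydrolysis is the last step.
2. Both aryl–CH2 bonds are cut together. A twofold Catellani cine-alkylation (ortho C–H alkylation, hydrogen in place of iodine) joins one diiodo diaryl ether to two 2-(chloromethyl)imidazoles.
3. Structural feature: in ring A (C1 O-aryl, C2 CH2, C3 H, C4 OMe) the lone C3–H sits between C2 and C4. In ring B (C1' O, C2' H, C3' CH2) the lone C2'–H sits between C1' and C3'. Iodine on C3 and C2' leaves C2 and C3' as the only open ortho carbons.
4. The diiodide comes from 2-iodophenol and 4-methoxyphenylboronic acid (Chan–Lam coupling, then iodination ortho to OMe). The chloride comes from N,N-dimethylimidazole-1-sulfonamide (C2 formylation, reduction, chlorination).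
5. No ring is formed at any stage; both benzene rings and both imidazoles are bought.

Key step: step 6

Remark: Lepidine C is achiral and the N–H tautomers of each imidazole are one compound, so no stereochemical or tautomeric control is needed.

Step 1
Reactants: 1 2-iodophenol; 2 4-methoxyphenylboronic acid
Product: 3 1-iodo-2-(4-methoxyphenoxy)benzene
Conditions: 2 (2 equiv), Cu(OAc)2 (1 equiv), pyridine (5 equiv), 4 Å MS, CH2Cl2, air, rt
Reagents that add atoms: none
Why: The Chan–Lam oxidative C–O coupling runs at room temperature through an aryl copper phenoxide, so the diaryl ether forms while the C–I bond of 1, which a palladium or hot Ullmann coupling would attack, stays intact.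

Step 2
Reactants: 3 1-iodo-2-(4-methoxyphenoxy)benzene
Product: 4 2-iodo-4-(2-iodophenoxy)-1-methoxybenzene
Conditions: NIS (1.05 equiv), CF3CO2H (0.3 equiv), MeCN, 0 °C to rt, dark
Reagents that add atoms: N-iodosuccinimide, O=C1CCC(=O)N1I
Why: Electrophilic aromatic iodination with acid-activated NIS should go to ring A, the only ring with two oxygen donors and no deactivating iodine, and there to one of the two equivalent carbons ortho to OMe, because methoxy is the stronger donor and the carbons beside the twisted 2-iodophenoxy group are more crowded, in line with other electrophilic substitutions of 4-aryloxyanisoles.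

Step 3
Reactants: 5 N,N-dimethylimidazole-1-sulfonamide
Product: 8 2-formyl-N,N-dimethylimidazole-1-sulfonamide, via 2-lithio sulfamoylimidazole 6 (not isolated), via lithium hemiaminal alkoxide 7 (not isolated)
Conditions: n-BuLi (1.1 equiv), THF, −78 °C; DMF (3 equiv), −78 °C to rt; aq. NH4Cl
Reagents that add atoms: N,N-dimethylformamide, CN(C)C=O
Why: Directed lithiation takes place at C2, the most acidic imidazole C–H and the one next to the coordinating sulfamoyl group, and formylation with DMF stops at the aldehyde stage because the tetrahedral adduct 7 survives until the quench.

Step 4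
Reactants: 8 2-formyl-N,N-dimethylimidazole-1-sulfonamide
Product: 9 2-(hydroxymethyl)-N,N-dimethylimidazole-1-sulfonamide
Conditions: NaBH4, MeOH, 0 °C
Reagents that add atoms: none
Why: Borohydride reduction of an aldehyde is chemoselective and leaves the sulfamoyl group and the imidazole ring untouched.

Step 5
Reactants: 9 2-(hydroxymethyl)-N,N-dimethylimidazole-1-sulfonamide
Product: 10 2-(chloromethyl)-N,N-dimethylimidazole-1-sulfonamide
Conditions: SOCl2 (1.5 equiv), CH2Cl2, 0 °C to rt; cold aq. NaHCO3 wash; used soon after preparation
Reagents that add atoms: thionyl chloride, O=S(Cl)Cl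
Why: Deoxychlorination through a chlorosulfite gives the heterobenzylic chloride, and the electron-withdrawing sulfamoyl group lowers the nucleophilicity of N3 enough that the free base should not quaternise itself if kept cold and used promptly.

Step 6
Reactants: 4 2-iodo-4-(2-iodophenoxy)-1-methoxybenzene; 10 2-(chloromethyl)-N,N-dimethylimidazole-1-sulfonamide (two molecules are incorporated)
Product: 12 bis(N-dimethylsulfamoyl) Lepidine C, via ring B monoalkylated monoiodide 11 (not isolated)
Conditions: Pd(OAc)2 (20 mol %), P(2-furyl)3 (44 mol %), norbornene (4 equiv), Cs2CO3 (6 equiv), powdered HCO2Na (4 equiv), 10 (5 equiv), MeCN, 85 °C, sealed tube, Ar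
Reagents that add atoms: none
Why: At each C–I bond zerovalent palladium inserts, norbornene carbopalladates the aryl palladium iodide, and carbonate-assisted palladation of the one free ortho C–H (C2 of ring A, C3' of ring B) closes a five-membered aryl–norbornyl palladacycle of divalent palladium; chloride 10 (or the iodide made from it by accumulating CsI) then adds oxidatively to give tetravalent palladium, reductive elimination forms the aryl–CH2 bond, the doubly ortho-flanked norbornyl palladium expels norbornene by β-carbon elimination, and formate exchange, loss of CO2 and C–H reductive elimination put hydrogen where iodine stood. This is the Catellani ortho-alkylation with hydride termination, a known way from ortho-substituted aryl iodides to meta-substituted arenes that accepts benzylic chlorides as electrophiles, applied here to two iodides of one molecule and to an azolylmethyl chloride whose N3 is made a poor ligand and a poor nucleophile by the sulfamoyl group. No ring is closed in the product and no stereocentre is formed. Site selectivity needs no reagent control, because OMe blocks one side of the ring A iodide and the ether oxygen blocks one side of the ring B iodide, and these same substituents let norbornene leave after a single alkylation. The step needs norbornene insertion to outrun formate reduction of the first aryl palladium iodide, and hydride capture to outrun closure of the ring B aryl palladium onto ring A (dibenzofuran formation), which excess norbornene, sparingly soluble HCO2Na in MeCN and a moderate temperature should secure, while the surplus of 10 covers its loss to formate and carbonate. Ring B, whose C3'–H is unhindered, should react first to give 11, and the slower event is palladation of the ring A C2–H beside the aryloxy group, which should be tolerable because oxygen is a small neighbour whose aryl group can turn away.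

Step 7
Reactants: 12 bis(N-dimethylsulfamoyl) Lepidine C
Product: 13 Lepidine C
Conditions: 2 M aq. HCl, 1,4-dioxane, reflux; then aq. NaOH to pH 9–10, extraction
Reagents that add atoms: none
Why: Acid hydrolysis of the N–S bond of an N-sulfamoylimidazole, with protonated imidazole as the leaving group, is the standard removal of this group and spares the aryl methyl ether, the diaryl ether and both benzylic CH2 groups.

**Compound list**
1 | 2-iodophenol | Oc1ccccc1I | starting material
2 | 4-methoxyphenylboronic acid | COc1ccc(B(O)O)cc1 | starting material
3 | 1-iodo-2-(4-methoxyphenoxy)benzene | COc1ccc(Oc2ccccc2I)cc1 | intermediate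
4 | 2-iodo-4-(2-iodophenoxy)-1-methoxybenzene | COc1ccc(Oc2ccccc2I)cc1I | intermediate
5 | N,N-dimethylimidazole-1-sulfonamide | CN(C)S(=O)(=O)n1ccnc1 | starting material
6 | 2-lithio-N,N-dimethylimidazole-1-sulfonamide | [Li]c1nccn1S(=O)(=O)N(C)C | intermediate
7 | lithium (dimethylamino)[1-(dimethylsulfamoyl)imidazol-2-yl]methanolate | [Li+].[O-]C(N(C)C)c1nccn1S(=O)(=O)N(C)C | intermediate
8 | 2-formyl-N,N-dimethylimidazole-1-sulfonamide | CN(C)S(=O)(=O)n1ccnc1C=O | intermediate
9 | 2-(hydroxymethyl)-N,N-dimethylimidazole-1-sulfonamide | CN(C)S(=O)(=O)n1ccnc1CO | intermediate
10 | 2-(chloromethyl)-N,N-dimethylimidazole-1-sulfonamide | CN(C)S(=O)(=O)n1ccnc1CCl | intermediate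
11 | 2-[[3-(3-iodo-4-methoxyphenoxy)phenyl]methyl]-N,N-dimethylimidazole-1-sulfonamide | COc1ccc(Oc2cccc(Cc3nccn3S(=O)(=O)N(C)C)c2)cc1I | intermediate
12 | bis(N-dimethylsulfamoyl) Lepidine C, 2-[[3-[2-[[1-(dimethylsulfamoyl)imidazol-2-yl]methyl]-4-methoxyphenoxy]phenyl]methyl]-N,N-dimethylimidazole-1-sulfonamide | COc1ccc(Oc2cccc(Cc3nccn3S(=O)(=O)N(C)C)c2)c(Cc2nccn2S(=O)(=O)N(C)C)c1 | intermediate
13 | Lepidine C, 2-[[3-[2-(1H-imidazol-2-ylmethyl)-4-methoxyphenoxy]phenyl]methyl]-1H-imidazole | COc1ccc(Oc2cccc(Cc3ncc[nH]3)c2)c(Cc2ncc[nH]2)c1 | target

**Step count**
Total steps: 7. Longest linear sequence: 5 steps (5 → 8 → 9 → 10 → 12 → 13). The diiodide branch (1 + 2 → 3 → 4) adds 2 steps and joins at step 6.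

**Steps most likely to fail**

Step 6.
- Risks: Palladation of the ring A C–H beside the aryloxy group may stall, so that this iodide is only reduced or keeps norbornene attached. Formate may reduce the aryl palladium iodides before norbornene inserts. The ring B aryl palladium may close onto ring A. The chloride may be consumed by formate or carbonate.
- Fallback: this sets out from 10 and returns at 12. It gives up the cine relay and places the halogens on the carbons that carry the CH2 groups. Chan–Lam coupling of commercial 2-bromo-4-methoxyphenol with commercial 3-bromophenylboronic acid (Cu(OAc)2, pyridine, CH2Cl2, air, rt) would give 2-bromo-1-(3-bromophenoxy)-4-methoxybenzene F1. Chloride 10 would be inserted by zinc dust in the presence of LiCl in THF to give [1-(dimethylsulfamoyl)imidazol-2-yl]methylzinc chloride F2. A twofold Negishi coupling of the dibromide with this zinc reagent (Pd(OAc)2, SPhos, THF, 50 °C) would deliver 12.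

Step 2.
- Risks: The iodinating agent may attack beside the aryloxy oxygen of ring A or para to the ether oxygen on ring B, or a second iodination may occur, giving isomers that are hard to separate.
- Fallback: this sets out from 1 and returns at 4. It fixes the position through a nitrogen substituent that is bought in place. Chan–Lam coupling of 1 with commercial 4-methoxy-3-nitrophenylboronic acid would give 4-(2-iodophenoxy)-1-methoxy-2-nitrobenzene F3. Reduction with iron powder and NH4Cl in aqueous EtOH, which spares the C–I bond, would give 5-(2-iodophenoxy)-2-methoxyaniline F4. Diazotisation (NaNO2, aq. HCl, 0 °C) would give 5-(2-iodophenoxy)-2-methoxybenzenediazonium chloride F5, and Sandmeyer-type iodination with KI would give 4.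

Step 1.
- Risks: C–O coupling of the hindered and weakly nucleophilic ortho-iodophenol may be slow, with protodeboronation and oxidation of the boronic acid taking over.
- Fallback: this sets out from 1 and returns at 3. It uses no metal. The potassium phenoxide of 1 (t-BuOK, THF) would be O-arylated with commercial bis(4-methoxyphenyl)iodonium triflate at rt to 40 °C by ligand coupling on the diaryliodonium salt, which gives 3 directly and makes no new intermediate.

**Further compounds**
F1 | step 6 | 2-bromo-1-(3-bromophenoxy)-4-methoxybenzene | COc1ccc(Oc2cccc(Br)c2)c(Br)c1
F2 | step 6 | [1-(dimethylsulfamoyl)imidazol-2-yl]methylzinc chloride | CN(C)S(=O)(=O)n1ccnc1C[Zn]Cl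
F3 | step 2 | 4-(2-iodophenoxy)-1-methoxy-2-nitrobenzene | COc1ccc(Oc2ccccc2I)cc1[N+](=O)[O-]
F4 | step 2 | 5-(2-iodophenoxy)-2-methoxyaniline | COc1ccc(Oc2ccccc2I)cc1N
F5 | step 2 | 5-(2-iodophenoxy)-2-methoxybenzenediazonium chloride | COc1ccc(Oc2ccccc2I)cc1[N+]#N.[Cl-]
F0 | step 1 | none | none
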